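**Assumption:** the (S,S)-configured IDPi catalyst is taken to expose the Si face of O-silylated decanal (giving 5R). This sense is unproven for this substrate pair, so it is checked on a test scale (chiral HPLC or Mosher ester of 6), and the (R,R)-antipode is used if it is reversed.

**Retrosynthetic overview**
1. No ring is formed. The only ring, the guaiacol arene, is bought with zingerone 1, and the target is an acyclic syn-1,3-diol.
2. C4–C5 (aldol) disconnection: 1 is converted through its dilithium phenoxide-enolate 2 into the regiodefined bis(trimethylsilyl) enol ether 3. Compound 3 adds to decanal 4 under a chiral, metal-free IDPi acid to give, through silylated adduct 5, (R)-[10]-gingerol 6. This sets C5 from achiral materials.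
3. C3–H disconnection: 1,3-syn reduction of 6 through boron chelate 7 and cyclic borate 8 relays C5 to C3 and gives target 9.
4. Three steps instead of a two-step direct amine-catalysed aldol: pre-forming 3 fixes the site of enolisation, allows near 1:1 stoichiometry, and removes the amine that causes decanal self-aldol and dehydration to the shogaol.

**Catalyst for step 2:** (S,S)-IDPi is the imidodiphosphorimidate Brønsted acid HN[P(=NSO2CF3)(binaphthyl-2,2'-diyl-dioxy)]2, assembled from two (S)-3,3'-bis[3,5-bis(trifluoromethyl)phenyl]-1,1'-bi-2-naphthol units.

**Step 1**
Reactants: 1 zingerone [4-(4-hydroxy-3-methoxyphenyl)butan-2-one]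
Product: 3 2-trimethylsilyloxy-4-(3-methoxy-4-trimethylsilyloxyphenyl)but-1-ene, via dilithium phenoxide-enolate 2 (not isolated)
Conditions: LiN(iPr)2 (2.2 equiv), THF, −78 °C, 45 min (1 added to the base); Me3SiCl (2.6 equiv), −78 to 0 °C; pentane, filtration under argon, Kugelrohr distillation
Reagents that add atoms: chlorotrimethylsilane (C[Si](C)(C)Cl)
Why: Kinetic enolisation with a hindered lithium amide at −78 °C removes the phenol proton and then a proton of the less hindered CH3 group, and O-silylation of both oxyanions (kinetic silyl enol ether formation) fixes the terminal enol ether; no stereocentre is formed.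

**Step 2**
Reactants: 3 2-trimethylsilyloxy-4-(3-methoxy-4-trimethylsilyloxyphenyl)but-1-ene; 4 decanal
Product: 6 (R)-[10]-gingerol [(5R)-5-hydroxy-1-(4-hydroxy-3-methoxyphenyl)tetradecan-3-one], via bis-silyl aldol adduct 5 (not isolated)
Conditions: (S,S)-IDPi (1 mol%), 3 (1.2 equiv), toluene, −78 °C, 24 h; then 1 M HCl, THF, 0 °C, 15 min
Reagents that add atoms: none
Why: Proposed new method: the confined strong acid is silylated by 3 to a silylium–imidodiphosphorimidate ion pair that O-silylates decanal, the resulting silyloxocarbenium ion is held in the chiral anion pocket so that the terminal CH2 of 3 attacks only its Si face (giving 5R), silyl transfer from the adduct to the next aldehyde turns the catalyst over, and because no base or amine is present decanal cannot self-condense; the closest known reaction type is the silylium-based, chiral-counteranion-directed Mukaiyama aldol of silyl ketene acetals and aldehyde-derived enolsilanes with aldehydes, here extended to a methyl-ketone-derived 2-silyloxy-1-alkene and an unbranched aliphatic aldehyde.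

**Step 3**
Reactants: 6 (R)-[10]-gingerol
Product: 9 (3S,5R)-1-(4-hydroxy-3-methoxyphenyl)tetradecane-3,5-diol (the target), via diethylboron chelate 7 (not isolated), via cyclic sodium diethylborate 8 (not isolated)
Conditions: Et2BOMe (1.5 equiv), THF/MeOH 4:1, −78 °C, 30 min; NaBH4 (1.5 equiv), −78 °C, 4 h; AcOH; MeOH co-evaporation
Reagents that add atoms: none
Why: Narasaka–Prasad reduction: the diethylboron chelate of the β-hydroxy ketone adopts a half-chair with the nonyl group pseudo-equatorial, and external hydride adds axially through a chair-like transition state, so the C5 (R) centre dictates the 1,3-syn diol and the new C3 centre is S.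

**Compound list**
1 | zingerone, 4-(4-hydroxy-3-methoxyphenyl)butan-2-one | CC(=O)CCc1ccc(O)c(OC)c1 | starting material
2 | dilithium 4-(3-methoxy-4-oxidophenyl)but-1-en-2-olate (phenoxide-enolate of 1) | [Li+].[Li+].C=C([O-])CCc1ccc([O-])c(OC)c1 | intermediate (not isolated)
3 | 2-trimethylsilyloxy-4-(3-methoxy-4-trimethylsilyloxyphenyl)but-1-ene | C=C(O[Si](C)(C)C)CCc1ccc(O[Si](C)(C)C)c(OC)c1 | intermediate
4 | decanal | CCCCCCCCCC=O | starting material
5 | (5R)-1-(3-methoxy-4-trimethylsilyloxyphenyl)-5-trimethylsilyloxytetradecan-3-one | CCCCCCCCC[C@@H](O[Si](C)(C)C)CC(=O)CCc1ccc(O[Si](C)(C)C)c(OC)c1 | intermediate (not isolated)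
6 | (R)-[10]-gingerol, (5R)-5-hydroxy-1-(4-hydroxy-3-methoxyphenyl)tetradecan-3-one | CCCCCCCCC[C@@H](O)CC(=O)CCc1ccc(O)c(OC)c1 | intermediate
7 | (5R)-5-(diethylboranyloxy)-1-(4-hydroxy-3-methoxyphenyl)tetradecan-3-one (boron chelated by the ketone oxygen; dative bond not drawn) | CCCCCCCCC[C@@H](OB(CC)CC)CC(=O)CCc1ccc(O)c(OC)c1 | intermediate (not isolated)
8 | sodium (4S,6R)-2,2-diethyl-4-[2-(4-hydroxy-3-methoxyphenyl)ethyl]-6-nonyl-1,3,2-dioxaborinan-2-uide | CCCCCCCCC[C@@H](O1)C[C@@H](O[B-]1(CC)CC)CCc2ccc(O)c(OC)c2.[Na+] | intermediate (not isolated)
9 | (3S,5R)-1-(4-hydroxy-3-methoxyphenyl)tetradecane-3,5-diol | CCCCCCCCC[C@@H](O)C[C@@H](O)CCc1ccc(O)c(OC)c1 | target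

**Total step count:** 3
**Longest linear sequence:** 3 (1 → 3 → 6 → 9)

**Steps most likely to fail**

1. **Step 2 (proposed new step).** The risks are an unproven level and sense of enantioselectivity, acid-induced trimerisation of decanal, and poisoning of the catalyst by traces of amine carried over from step 1. The fallback is known chemistry. It sets out from 1 (with 4) and comes back at 6. It is a direct enamine aldol: D-proline (30 mol%), 1 in fivefold excess (recovered), 4 added by syringe pump over 24 h, CHCl3/DMSO 4:1, 4 °C. The enamine forms on the CH3 side and attacks the Si face of decanal through the hydrogen-bonded chair transition state established for proline aldols, giving 5R. This reaction class is known to give only moderate yield and ee with unbranched aldehydes, so the ee is upgraded by recrystallising 9. No new compound is made.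

2. **Step 1.** The risks are 5–10% of the internal enol ether regioisomer (which would give a branched aldol), hydrolytic lability of 3, and residual amine. The fallback sets out from 1 and comes back at 3. It avoids the dianion by working in two stages. First only the phenol is silylated with hexamethyldisilazane (0.6 equiv) and catalytic Me3SiCl at 60 °C to give distillable 4-(3-methoxy-4-trimethylsilyloxyphenyl)butan-2-one F1. F1 is then added to lithium 2,2,6,6-tetramethylpiperidide (1.1 equiv) in THF at −78 °C with Me3SiCl already present, so that lithium 4-(3-methoxy-4-trimethylsilyloxyphenyl)but-1-en-2-olate F2 is trapped as it forms and gives 3 with higher terminal selectivity.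

3. **Step 3.** The risks are that the free phenol competes for boron so chelation is incomplete and the syn:anti ratio drops, and that boron residues are hard to remove. The fallback sets out from 6 and comes back at 9. It replaces chelate (substrate) control by catalyst control: a ketoreductase selected from a commercial enzyme panel for (3S)-selective hydride delivery, with NADP+ and isopropanol recycling, KH2PO4/K2HPO4 buffer pH 7, 10% DMSO, 30 °C. No new compound is made.

**Further compounds**
F1 | step 1 | 4-(3-methoxy-4-trimethylsilyloxyphenyl)butan-2-one | CC(=O)CCc1ccc(O[Si](C)(C)C)c(OC)c1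
F2 | step 1 | lithium 4-(3-methoxy-4-trimethylsilyloxyphenyl)but-1-en-2-olate | [Li+].C=C([O-])CCc1ccc(O[Si](C)(C)C)c(OC)c1
F0 | step 2 | none | none
F0 | step 3 | none | none
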